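In a one-step world, one substrate gives one product and a flask holds little more than a rate. Here two mirror-image substrates compete for a fed reagent on a single-handed free catalyst, while a racemization catalyst can turn either substrate into the other. Without that exchange, a racemate carried to full conversion gives equal amounts of both products, whatever the free catalyst prefers.

| setting | elm | alder | birch | flask |
|---|---|---|---|---|
| left-handed substrate | 0.15 M | 0.15 M | 0.15 M | 0.15 M |
| right-handed substrate | 0.15 M | 0.15 M | 0.15 M | 0.15 M |
| reagent | 0.30 M (fed, over 1.5 h) | 0.30 M (fed, over 1.5 h) | 0.60 M (fed, over 1.5 h) | 0.300 M (fed, over 1.5 h) |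
| free catalyst | 0.30 mM | 0.30 mM | 0.30 mM | 0.30 mM |
| racemization catalyst | 2.1 mM | 3.3 mM | 1.5 mM | 1.5 mM |
| impurity | 32 µM | 32 µM | 32 µM | 32 µM |
| remark | run made earlier | run made earlier | run made earlier |  |
| time |  |  |  | 6.0 h |

| run | time / h | left-handed product / % | right-handed product / % |
|---|---|---|---|
| elm | 0.500 | 19.7 | 12.0 |
| elm | 0.833 | 33.6 | 18.3 |
| elm | 1.33 | 52.6 | 27.3 |
| elm | 2.00 | 62.6 | 34.1 |
| elm | 4.00 | 63.9 | 34.8 |
| elm | 6.00 | 65.8 | 34.3 |
| alder | 0.417 | 16.4 | 9.0 |
| alder | 1.33 | 51.5 | 27.0 |
| alder | 2.00 | 62.8 | 33.3 |
| alder | 3.00 | 64.3 | 32.7 |
| alder | 5.00 | 64.3 | 33.3 |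
| alder | 6.00 | 65.9 | 33.6 |
| birch | 0.500 | 34.8 | 20.1 |
| birch | 0.833 | 58.2 | 31.9 |
| birch | 1.50 | 63.7 | 34.0 |
| birch | 3.00 | 63.6 | 33.7 |
| birch | 6.00 | 67.0 | 33.4 |

(each reading ± 1 percentage point)

- free catalyst is single-handed; left-handed substrate and right-handed substrate are mirror images of each other, charged as a racemate, each of them at the stated concentration
- the numbers in the tables scatter by 1 percentage point (one standard deviation)
- an excess is the difference of the two amounts in percent of their sum
- an excess is below zero if the other one leads

- left-handed product and right-handed product together, in percent of the left-handed substrate and right-handed substrate charged together, at 6.0 h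
- excess of left-handed product over right-handed product in the product at 6.0 h
- whether the exchange between left-handed substrate and right-handed substrate keeps pace with the reaction: how far the product's excess at 6.0 h gets from its value without exchange to its value with instant exchange (above 80% keeps pace, below 20% hardly takes part, else lags behind)

The earlier runs form a ladder, read here rung by rung. Exchange comes first. At 6.0 h, birch, with 1.5 mM racemization catalyst and the doubled feed, reads 2.01 to one for left-handed against right-handed product. Alder, with 3.3 mM, reads 1.96 to one, although both totals stand near complete conversion. Feed comes next: by 1.3 h, elm has received reagent for 88.7% of its two substrates together and reads 79.9% product, so the product trails the feed closely. Last comes the tail: elm's total reads 96.7% at 2.0 h and 100% at 6.0 h.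

The readings from 3.0 h on give 1.93 as the selectivity factor s, the ratio in which the two products form while the two substrates stand equal. Its excess is (s − 1)/(s + 1). The flask has racemization catalyst per reagent fed at twice birch's, so by this reckoning exchange keeps pace in the flask, and the excess comes to 31.7%. The flask's reagent and feed match elm's, and the 6.0 h totals of elm and alder put y near 99.8%.

The forecast gives 99% product (97% to 100%) at an excess of 31.5% (29.5% to 33.5%), and calls the flask “safely inside that regime”, so that exchange keeps pace.

The flask gives 99.1% product at an excess of 31.3%, and exchange keeps pace, getting 98% of the way.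

    reagent + free catalyst + left-handed substrate → free catalyst + left-handed product (k = 130 M⁻² s⁻¹)
    reagent + free catalyst + right-handed substrate → free catalyst + right-handed product (k = 67.0 M⁻² s⁻¹)
    left-handed substrate + racemization catalyst ⇌ right-handed substrate + racemization catalyst, rate k3*[racemization catalyst]*[left-handed substrate] forward; the back reaction follows from the equilibrium constant (k = 5.10 M⁻¹ s⁻¹)
    reagent + free catalyst → spent catalyst A (k = 0.00110 M⁻¹ s⁻¹)
    free catalyst + impurity → spent catalyst B (k = 650 M⁻¹ s⁻¹)

In the flask at 1.50 h, right-handed substrate leads left-handed substrate by an excess of 1.86% among what is left. The neighbour charged with 0.075 M reagent ends with 0% reagent and 25.0% product. The factor s splits that total into 16.5% left-handed product, and that flask holds 16.5%.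

All runs were computed with constants of no real substance, and the scatter is random.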